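## Retrosynthetic overview

- Target 16 is a trans-(3R,4R)-3,4-dibenzyloxolan-2-one. The catechol is unmasked last by hydrogenolysis of two benzyl ethers, and the trans relationship comes from base equilibration of C3.
- The lactone (O1–C2–C3–C4–C5) is the only ring built. It is closed in step 7, after the key bond, from a γ-hydroxy tert-butyl ester whose C5 carbinol comes from an N-acyloxazolidinone carbonyl.
- The strategy rests on the C3–C4 ring bond. It joins the two arylpropane halves, and C3 and C4 are each α to a carboxyl-level carbon (C2, and C5 before its reduction). The bond is therefore cut into two enolates, which are joined by oxidative heterocoupling.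
- The halves are imide 6 (from 3-(3,4-dihydroxyphenyl)propanoic acid and (S)-4-benzyloxazolidin-2-one) and tert-butyl ester 8 (from 3-(3,4-dimethoxyphenyl)propanoic acid).

Key step: step 5

Remark on the chemistry: lactone numbering is O1, C2 (C=O), C3 (3,4-dimethoxybenzyl), C4 (3,4-dihydroxybenzyl), C5 (OCH2). The coupling is assumed to control only the imide-derived centre. Compounds 11 to 14 are therefore each written as the pair of epimers at the ester-derived carbon (C2 of the butanoates, C3 of the lactone). The pair is carried unseparated and is converged in step 8; the (2R,3R) member of 11 maps directly onto the trans lactone.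

## Route

Step 1
Reactants: 1 3-(3,4-dihydroxyphenyl)propanoic acid
Product: 2 benzyl 3-[3,4-bis(benzyloxy)phenyl]propanoate
Conditions: BnBr (3.5 equiv), K2CO3 (4 equiv), DMF, 60 °C, under argon
Reagents that add atoms: benzyl bromide, BrCc1ccccc1
Why: Williamson etherification of both phenols and SN2 esterification of the carboxylate with the reactive benzylic bromide should go to completion in a polar aprotic solvent, and exclusion of air keeps the catechol from oxidising before it is capped.

Step 2
Reactants: 2 benzyl 3-[3,4-bis(benzyloxy)phenyl]propanoate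
Product: 3 3-[3,4-bis(benzyloxy)phenyl]propanoic acid
Conditions: LiOH·H2O (3 equiv), THF/MeOH/H2O, rt; then 1 M HCl
Reagents that add atoms: lithium hydroxide, [Li+].[OH-]
Why: Saponification (acyl–oxygen ester hydrolysis) removes only the benzyl ester, since aryl benzyl ethers are inert to aqueous hydroxide.

Step 3
Reactants: 3 3-[3,4-bis(benzyloxy)phenyl]propanoic acid; 4 (S)-4-benzyloxazolidin-2-one
Product: 6 (4S)-4-benzyl-3-{3-[3,4-bis(benzyloxy)phenyl]propanoyl}-1,3-oxazolidin-2-one, via pivalic mixed anhydride 5 (not isolated)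
Conditions: PivCl (1.05 equiv), Et3N (2.5 equiv), THF, −20 °C; then LiCl (1.1 equiv), 4, −20 °C → rt
Reagents that add atoms: none
Why: N-acylation of the auxiliary through the mixed pivalic anhydride (LiCl/Et3N variant of the Evans auxiliary attachment) should be reliable because the lithium-coordinated oxazolidinone attacks the less hindered carbonyl of 5, and the auxiliary stereocentre is not touched.

Step 4
Reactants: 7 3-(3,4-dimethoxyphenyl)propanoic acid
Product: 8 tert-butyl 3-(3,4-dimethoxyphenyl)propanoate
Conditions: tBuOC(=NH)CCl3 (2 equiv), CH2Cl2/cyclohexane, rt, no added Lewis acid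
Reagents that add atoms: tert-butyl 2,2,2-trichloroacetimidate, CC(C)(C)OC(=N)C(Cl)(Cl)Cl
Why: tert-Butyl transfer from the trichloroacetimidate, which the carboxylic acid itself protonates, is a standard mild tert-butyl esterification that avoids strong acid on the electron-rich ring.

Step 5
Reactants: 6 (4S)-4-benzyl-3-{3-[3,4-bis(benzyloxy)phenyl]propanoyl}-1,3-oxazolidin-2-one (1.0 equiv); 8 tert-butyl 3-(3,4-dimethoxyphenyl)propanoate (1.5 equiv)
Product: 11 tert-butyl (2RS,3R)-3-{[(4S)-4-benzyl-2-oxo-1,3-oxazolidin-3-yl]carbonyl}-4-[3,4-bis(benzyloxy)phenyl]-2-(3,4-dimethoxybenzyl)butanoate (pair of C2 epimers), via imide lithium Z-enolate 9 (not isolated), via ester lithium enolate 10 (not isolated)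
Conditions: LDA (2.6 equiv), THF, −78 °C, 45 min (6 and 8 added as one solution); then Fe(acac)3 (trivalent iron, 2.5 equiv) in THF, −78 °C → rt; aq. NH4Cl
Reagents that add atoms: none
Why: LDA converts both partners into lithium enolates that share mixed aggregates; one-electron oxidation by Fe(acac)3 gives an α-carbonyl radical that is captured by the second enolate, and a second one-electron oxidation of the resulting radical anion delivers the neutral succinate and Fe(acac)2 (divalent iron). The closest known reaction type is the iron- or copper-mediated oxidative cross-coupling of an N-acyloxazolidinone enolate with an ester or ketone enolate to an unsymmetrical 2,3-disubstituted 1,4-dicarbonyl compound. No ring closes; one skeletal bond (the future C3–C4) and two stereocentres are formed. The future C4 is controlled by the auxiliary: in the lithium-chelated Z-enolate 9 the 4-benzyl group covers one face, so the new bond forms on the opposite face, which for the (S)-auxiliary gives the R centre. The future C3 (the ester α-carbon, C2 of 11) has no controlling element, so 11 is expected as both C2 epimers, which are not separated because the (2R) member leads directly to the trans lactone and the (2S) member is converged onto it in step 8. The step needs cross-coupling over homocoupling, which the unlike imide and ester enolates (different ease of oxidation, mixed aggregation) and the non-condensing tert-butyl ester should favour, and it needs facial selectivity at the imide carbon, which the auxiliary supplies.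

Step 6
Reactants: 11 tert-butyl (2RS,3R)-3-{[(4S)-4-benzyl-2-oxo-1,3-oxazolidin-3-yl]carbonyl}-4-[3,4-bis(benzyloxy)phenyl]-2-(3,4-dimethoxybenzyl)butanoate
Product: 12 tert-butyl (2RS,3R)-4-[3,4-bis(benzyloxy)phenyl]-2-(3,4-dimethoxybenzyl)-3-(hydroxymethyl)butanoate
Conditions: LiBH4 (2.5 equiv), THF, 0 °C; aq. NH4Cl
Reagents that add atoms: none
Why: Reductive cleavage of the N-acyloxazolidinone should occur because hydride adds to the more electrophilic exocyclic imide carbonyl and the released aldehyde is reduced on to the primary alcohol, while the hindered tert-butyl ester is spared at 0 °C and the C3 centre, no longer α to a carbonyl, keeps its configuration.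

Step 7
Reactants: 12 tert-butyl (2RS,3R)-4-[3,4-bis(benzyloxy)phenyl]-2-(3,4-dimethoxybenzyl)-3-(hydroxymethyl)butanoate
Product: 14 (3RS,4R)-4-[3,4-bis(benzyloxy)benzyl]-3-(3,4-dimethoxybenzyl)oxolan-2-one (cis/trans pair at C3), via hydroxy acid 13 (not isolated)
Conditions: TFA/CH2Cl2 (1:4), 0 °C → rt, 1–2 h; evaporate; aq. NaHCO3
Reagents that add atoms: none
Why: Acidolysis of the tert-butyl ester with loss of isobutylene, followed by acid-catalysed 5-exo-trig lactonisation of the γ-hydroxy acid, closes the oxolan-2-one ring, and aryl benzyl and methyl ethers should tolerate brief exposure to dilute TFA while C4 is unaffected.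

Step 8
Reactants: 14 (3RS,4R)-4-[3,4-bis(benzyloxy)benzyl]-3-(3,4-dimethoxybenzyl)oxolan-2-one
Product: 15 (3R,4R)-4-[3,4-bis(benzyloxy)benzyl]-3-(3,4-dimethoxybenzyl)oxolan-2-one
Conditions: DBU (1.0 equiv), toluene, 60 °C
Reagents that add atoms: none
Why: Thermodynamic epimerisation through the lactone enolate should drain the cis isomer into trans-(3R,4R) 15, because only C3 (α to C2) is acidic, the 3,4-trans arrangement of the two benzyl groups is the more stable one, and C4 stays fixed.

Step 9
Reactants: 15 (3R,4R)-4-[3,4-bis(benzyloxy)benzyl]-3-(3,4-dimethoxybenzyl)oxolan-2-one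
Product: 16 (3R,4R)-4-(3,4-dihydroxybenzyl)-3-(3,4-dimethoxybenzyl)oxolan-2-one
Conditions: H2 (1 atm), 10% Pd/C (zerovalent palladium on carbon), EtOAc/EtOH, rt; filtration and concentration under argon
Reagents that add atoms: none
Why: Catalytic hydrogenolysis of the two aryl benzyl ethers releases the catechol under neutral conditions that leave the lactone, the aryl methyl ethers and both stereocentres untouched.

## Compound list

1 | 3-(3,4-dihydroxyphenyl)propanoic acid | OC(=O)CCc1ccc(O)c(O)c1 | starting material
2 | benzyl 3-[3,4-bis(benzyloxy)phenyl]propanoate | O=C(CCc1ccc(OCc2ccccc2)c(OCc2ccccc2)c1)OCc1ccccc1 | intermediate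
3 | 3-[3,4-bis(benzyloxy)phenyl]propanoic acid | OC(=O)CCc1ccc(OCc2ccccc2)c(OCc2ccccc2)c1 | intermediate
4 | (S)-4-benzyloxazolidin-2-one | O=C1N[C@@H](Cc2ccccc2)CO1 | starting material
5 | 3-[3,4-bis(benzyloxy)phenyl]propanoic pivalic anhydride | CC(C)(C)C(=O)OC(=O)CCc1ccc(OCc2ccccc2)c(OCc2ccccc2)c1 | intermediate
6 | (4S)-4-benzyl-3-{3-[3,4-bis(benzyloxy)phenyl]propanoyl}-1,3-oxazolidin-2-one | O=C(CCc1ccc(OCc2ccccc2)c(OCc2ccccc2)c1)N1C(=O)OC[C@@H]1Cc1ccccc1 | intermediate
7 | 3-(3,4-dimethoxyphenyl)propanoic acid | COc1ccc(CCC(=O)O)cc1OC | starting material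
8 | tert-butyl 3-(3,4-dimethoxyphenyl)propanoate | COc1ccc(CCC(=O)OC(C)(C)C)cc1OC | intermediate
9 | lithium Z-enolate of imide 6 (O–Li cis to the arylmethyl group) | [Li]O/C(=C\Cc1ccc(OCc2ccccc2)c(OCc2ccccc2)c1)N1C(=O)OC[C@@H]1Cc1ccccc1 | intermediate
10 | lithium enolate of ester 8 (double-bond geometry not defined) | [Li]OC(=CCc1ccc(OC)c(OC)c1)OC(C)(C)C | intermediate
11 | tert-butyl (2RS,3R)-3-{[(4S)-4-benzyl-2-oxo-1,3-oxazolidin-3-yl]carbonyl}-4-[3,4-bis(benzyloxy)phenyl]-2-(3,4-dimethoxybenzyl)butanoate (C2 epimer pair) | COc1ccc(CC(C(=O)OC(C)(C)C)[C@H](C(=O)N2C(=O)OC[C@@H]2Cc2ccccc2)Cc2ccc(OCc3ccccc3)c(OCc3ccccc3)c2)cc1OC | intermediate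
12 | tert-butyl (2RS,3R)-4-[3,4-bis(benzyloxy)phenyl]-2-(3,4-dimethoxybenzyl)-3-(hydroxymethyl)butanoate (C2 epimer pair) | COc1ccc(CC(C(=O)OC(C)(C)C)[C@H](CO)Cc2ccc(OCc3ccccc3)c(OCc3ccccc3)c2)cc1OC | intermediate
13 | (2RS,3R)-4-[3,4-bis(benzyloxy)phenyl]-2-(3,4-dimethoxybenzyl)-3-(hydroxymethyl)butanoic acid (C2 epimer pair) | COc1ccc(CC(C(=O)O)[C@H](CO)Cc2ccc(OCc3ccccc3)c(OCc3ccccc3)c2)cc1OC | intermediate
14 | (3RS,4R)-4-[3,4-bis(benzyloxy)benzyl]-3-(3,4-dimethoxybenzyl)oxolan-2-one (C3 epimer pair) | COc1ccc(CC2C(=O)OC[C@@H]2Cc2ccc(OCc3ccccc3)c(OCc3ccccc3)c2)cc1OC | intermediate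
15 | (3R,4R)-4-[3,4-bis(benzyloxy)benzyl]-3-(3,4-dimethoxybenzyl)oxolan-2-one | COc1ccc(C[C@H]2C(=O)OC[C@@H]2Cc2ccc(OCc3ccccc3)c(OCc3ccccc3)c2)cc1OC | intermediate
16 | (3R,4R)-4-(3,4-dihydroxybenzyl)-3-(3,4-dimethoxybenzyl)oxolan-2-one | COc1ccc(C[C@H]2C(=O)OC[C@@H]2Cc2ccc(O)c(O)c2)cc1OC | target

## Summary

Total step count: 9.
Longest linear sequence: 8 steps (1, 2, 3, 5, 6, 7, 8, 9); step 4 is the one-step branch to ester 8.

Steps most likely to fail:

1. Step 5. Homocoupling of either enolate may compete with the cross-coupling, and the face of the imide-derived carbon may be poorly discriminated if bond formation takes place from a species that is no longer chelated. The fallback sets out from 6 and comes back at 15, and it forms the two C–C bonds one after the other by enolate alkylation. Imide 6 is deprotonated with NaHMDS (THF, −78 °C) and alkylated with tert-butyl bromoacetate anti to the auxiliary benzyl group, which should give tert-butyl (3R)-3-{[(4S)-4-benzyl-2-oxo-1,3-oxazolidin-3-yl]carbonyl}-4-[3,4-bis(benzyloxy)phenyl]butanoate F1. Reduction with LiBH4 (THF, 0 °C) should give tert-butyl (3R)-4-[3,4-bis(benzyloxy)phenyl]-3-(hydroxymethyl)butanoate F2, and TFA/CH2Cl2 should close it to (4R)-4-[3,4-bis(benzyloxy)benzyl]oxolan-2-one F3. The lithium enolate of this lactone (LiHMDS, THF, −78 °C) is then alkylated with 3,4-dimethoxybenzyl bromide anti to the C4 substituent, which should give the trans lactone 15 directly.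

2. Step 6. Hydride may attack the ring carbonyl of the auxiliary because the exocyclic carbonyl sits next to a doubly branched carbon, or the liberated alkoxide may lactonise early and be reduced further. The fallback sets out from 11 and comes back at 12. It removes the auxiliary hydrolytically with LiOH/H2O2 (THF/H2O, 0 °C; Na2SO3 quench), which is selective for the exocyclic carbonyl and should give (2R,3RS)-2-[3,4-bis(benzyloxy)benzyl]-4-tert-butoxy-3-(3,4-dimethoxybenzyl)-4-oxobutanoic acid F4. Its free carboxylic acid is then reduced chemoselectively with BH3·SMe2 (THF, 0 °C → rt) in the presence of the tert-butyl ester to alcohol 12.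

3. Step 7. The tert-butyl cation may alkylate the electron-rich rings, or the acid may partly remove the benzyl ethers. The fallback sets out from 12 and comes back at 15, and it forms the lactone under base instead. Catalytic KOtBu in THF/t-BuOH at rt should make the alkoxide of 12 displace tert-butoxide intramolecularly, and the same medium, under proton exchange, should equilibrate C3, so the trans lactone 15 is reached without an acidic step and without new isolated compounds.

## Further compounds

F1 | step 5 | tert-butyl (3R)-3-{[(4S)-4-benzyl-2-oxo-1,3-oxazolidin-3-yl]carbonyl}-4-[3,4-bis(benzyloxy)phenyl]butanoate | CC(C)(C)OC(=O)C[C@@H](Cc1ccc(OCc2ccccc2)c(OCc2ccccc2)c1)C(=O)N1C(=O)OC[C@@H]1Cc1ccccc1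
F2 | step 5 | tert-butyl (3R)-4-[3,4-bis(benzyloxy)phenyl]-3-(hydroxymethyl)butanoate | CC(C)(C)OC(=O)C[C@@H](Cc1ccc(OCc2ccccc2)c(OCc2ccccc2)c1)CO
F3 | step 5 | (4R)-4-[3,4-bis(benzyloxy)benzyl]oxolan-2-one | O=C1C[C@@H](Cc2ccc(OCc3ccccc3)c(OCc3ccccc3)c2)CO1
F4 | step 6 | (2R,3RS)-2-[3,4-bis(benzyloxy)benzyl]-4-tert-butoxy-3-(3,4-dimethoxybenzyl)-4-oxobutanoic acid | COc1ccc(CC(C(=O)OC(C)(C)C)[C@H](C(=O)O)Cc2ccc(OCc3ccccc3)c(OCc3ccccc3)c2)cc1OC
F0 | step 7 | none | none
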